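All runs were generated by integration for substances that don't exist; scatter was added.

In a one-step world each hand goes to product by a single step of its own, so the ratio of the logarithms of the fractions left of each hand stays constant, and the excess follows from the exposure θ = ln(charge / c right-handed substrate).

| flask | left-handed substrate | right-handed substrate | reagent | remark | time |
|---|---|---|---|---|---|
| cedar | 0.30 M | 0.30 M | 1.8 M | run made earlier |  |
| summer | 0.30 M | 0.30 M | 0.900 M |  | 10 d |
| noon | 0.30 M | 0.30 M | 0.900 M |  | 3.0 d |

cedar run (percent of the left-handed substrate and right-handed substrate together charged)

| time / h | right-handed substrate / % | left-handed substrate / % | left-handed product / % |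
|---|---|---|---|
| 4.00 | 44.6 | 40.1 | 7.8 |
| 6.00 | 42.7 | 37.4 | 11.1 |
| 10.0 | 37.9 | 30.7 | 15.9 |
| 20.0 | 30.5 | 21.9 | 24.1 |
| 30.0 | 25.5 | 15.8 | 29.4 |
| 50.0 | 19.2 | 8.8 | 34.1 |

(standard deviation of a reading: 0.3 percentage points)

1. which of the two ends with the higher excess of right-handed substrate over left-handed substrate among what is left of the two ("neither" if they lie within 2 percentage points) (summer / noon / neither)
2. excess of right-handed substrate over left-handed substrate among what is left of the two at the end, summer
3. excess of right-handed substrate over left-handed substrate among what is left of the two at the end, noon

- reagent is single-handed; left-handed substrate and right-handed substrate are mirror images of each other, charged as a racemate, each of them at the stated concentration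
- an excess is the difference of the two amounts in percent of their sum
- an excess is below zero if the other one leads
- the handed part of reagent does not stay in what it makes, so the products of the two hands are mirror images too

The last cedar reading gives

s = ln(c left-handed substrate / charge) / ln(c right-handed substrate / charge) = 1.82

This selectivity factor is a scattered reading, and it is not steady in the cedar run: the same ratio reads 1.93 at 4.00 h and falls to 1.67 at 20.0 h, with the last reading above that. Noon is summer stopped at 3.0 d, so the opposite outcome needs the excess to gain less than 2 percentage points after that time. With excess = tanh((s − 1)θ/2), the gain is about (s − 1)/2 per unit of θ at small excess, which sets the limit: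

θ gained < 0.0491, or 2.92 × 10⁻⁴ h⁻¹ on average

The cedar run was still gaining 0.0142 h⁻¹ between its last two readings, 48.6 times that pace, and the reagent charge of summer is lower than that of the cedar run by a factor of 2.00. My reckoning therefore puts summer ahead, without giving an excess of its own.

The forecast says summer, with 31% for summer and 22% for noon: “selectivity is modest and steady”.

The flask gives summer, with 26.5% for summer and 20.4% for noon.

    right-handed substrate ⇌ achiral form (K = 0.650, k = 2.13 × 10⁻⁶ s⁻¹)
    reagent + left-handed substrate → left-handed product (k = 7.24 × 10⁻⁶ M⁻¹ s⁻¹)
    left-handed product ⇌ right-handed product (k = 1.61 × 10⁻⁶ s⁻¹)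
    reagent ⇌ dormant form (K = 0.480, k = 5.50 × 10⁻⁶ s⁻¹)
    achiral form → waste (k = 1.86 × 10⁻⁶ s⁻¹)
    left-handed substrate ⇌ achiral form (K = 0.650, k = 2.13 × 10⁻⁶ s⁻¹)
    reagent + right-handed substrate → right-handed product (k = 3.54 × 10⁻⁶ M⁻¹ s⁻¹)

At the end of summer, s taken from what is left is 1.30, less than the cedar reading, and a constant 1.82 on its right-handed substrate would give 62.9%. Each hand exchanges with the achiral form at a relaxation half-life of 1.48 d, short against 10 d. With 0.23 M of reagent the same flask keeps 39% of its left-handed substrate and 44% of its right-handed substrate, so s is 1.15, lower again. A constant 1.82 there would give 32.4%, and the flask ends at 6.13%.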